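**Plan**

Retrosynthesis: the two hydroxyls go back to methyl ethers. The ring bond between the methyl-bearing carbon C3 and its oxygen-bearing neighbour C2 is cut by a retro-6π electrocyclization to a dienylketene. Ketene carbon C2 is tied back to C5 as a cyclobutenone (retro-4π), and the C5–C4 bond (1-methoxyallenyl anion) and the C6–pentadecyl bond (Grignard reagent) lead back to dimethyl squarate.
Forward: the squarate four-membered ring serves as a temporary ring. The allene is added first and the pentadecyl chain second (with 1,3-carbonyl transposition). One thermal step then expands the four-membered ring to the quinone ring, the only six-membered ring made, and hydrolysis of two methyl ethers ends the route.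
Enabling feature (numbering C1=O, C2–OH, C3–CH3, C4=O, C5–OH, C6–C15H31): C5, C6, C1 and C2 with their oxygens are the four carbons of squaric acid. C4–O is the methoxy carbon of an allene and C3–CH3 its central and terminal carbons, because a methyl-p-quinone is the tautomer of a 4-hydroxy-o-quinone methide.
Stereochemistry: the target has no stereocentre. The single carbinol centre of the cyclobutenones is racemic and becomes sp2 in the key step. The one geometry that matters (allene cis to ketene) comes from outward rotation of the hydroxyl.

Key step: step 5

Remark: 2,5-dihydroxy-1,4-benzoquinones exchange their two O–H···O=C protons rapidly (degenerate tautomerism), so the product of the last step and the structure written for the target are one compound.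

**Route**

Step 1
Reactants: 1 dimethyl squarate (3,4-dimethoxycyclobut-3-ene-1,2-dione); 2 methoxyallene (1-methoxypropa-1,2-diene)
Product: 5 2,3-dimethoxy-4-(1-methoxypropa-1,2-dien-1-yl)-4-(triethylsilyloxy)cyclobut-2-en-1-one (racemic), via 1-lithio-1-methoxyallene 3 (not isolated), via lithium alkoxide 4 (not isolated)
Conditions: 2, n-BuLi, THF, −40 °C; added to 1, THF, −78 °C; then Et3SiCl, −78 to 0 °C
Reagents that add atoms: chlorotriethylsilane CC[Si](CC)(CC)Cl
Why: α-Lithiation of the enol-ether allene and 1,2-addition of the organolithium to one of the two equivalent vinylogous-ester carbonyls of the squarate, followed by O-silylation of the tertiary lithium alkoxide in the same flask, should give the protected carbinol, whose new stereocentre is formed racemic and is erased later.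

Step 2
Reactants: 6 1-bromopentadecane
Product: 7 pentadecylmagnesium bromide (THF solution, titrated and used as such)
Conditions: Mg turnings, I2 (cat.), THF, 25–50 °C
Reagents that add atoms: magnesium [Mg]
Why: Insertion of magnesium into the primary C–Br bond is a standard Grignard reagent formation.

Step 3
Reactants: 5 2,3-dimethoxy-4-(1-methoxypropa-1,2-dien-1-yl)-4-(triethylsilyloxy)cyclobut-2-en-1-one; 7 pentadecylmagnesium bromide
Product: 10 2-methoxy-4-(1-methoxypropa-1,2-dien-1-yl)-3-pentadecyl-4-(triethylsilyloxy)cyclobut-2-en-1-one (racemic), via bromomagnesium alkoxide 8 (not isolated), via allylic trifluoroacetate 9 (not isolated)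
Conditions: 7, THF, −78 °C; (CF3CO)2O, −78 °C; H2O (pH 7 buffer), −78 to 0 °C
Reagents that add atoms: water O
Why: Grignard 1,2-addition to the only ring carbonyl, then O-trifluoroacetylation and hydrolytic allylic (1,3-carbonyl) transposition (ionisation to the cyclobutenyl cation stabilised by the distal methoxy group, attack of water at that carbon and loss of methanol) should place pentadecyl on C3 and the carbonyl next to C4; a direct 1,4-addition–elimination would lead to the same constitution, and the extra carbinol stereocentre of 8 (diastereomer mixture) disappears again.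

Step 4
Reactants: 10 2-methoxy-4-(1-methoxypropa-1,2-dien-1-yl)-3-pentadecyl-4-(triethylsilyloxy)cyclobut-2-en-1-one
Product: 11 4-hydroxy-2-methoxy-4-(1-methoxypropa-1,2-dien-1-yl)-3-pentadecylcyclobut-2-en-1-one (racemic)
Conditions: Bu4NF, AcOH, THF, 0 °C
Reagents that add atoms: none
Why: Fluoride-induced desilylation of the tertiary triethylsilyl ether, buffered with acetic acid so that no free alkoxide builds up next to the allene and the strained enone, should free the carbinol without touching the two enol ethers.

Step 5
Reactants: 11 4-hydroxy-2-methoxy-4-(1-methoxypropa-1,2-dien-1-yl)-3-pentadecylcyclobut-2-en-1-one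
Product: 14 2,5-dimethoxy-3-methyl-6-pentadecylcyclohexa-2,5-diene-1,4-dione, via dienylketene 12 (not isolated), via hydroxy o-quinone methide 13 (not isolated)
Conditions: toluene (degassed, dilute), 100 °C
Reagents that add atoms: none
Why: Heating should open the cyclobutenone by conrotatory 4π electrocyclic cleavage of the C1–C4 bond to dienylketene 12, whose electrophilic ketene carbon then bonds to the central (sp) carbon of the electron-rich 1-methoxyallene; this is the only C–C bond made in the step and the one that closes the six-membered ring. The closest known reaction type is the thermal ring expansion of squarate-derived 4-allenyl-4-oxycyclobutenones to o-quinone methides (Moore-type rearrangement). The ring closes in the thermal disrotatory 6π-electrocyclic mode of a hexatriene whose termini are the ketene carbon and the allene central carbon, which leaves the former allene terminus as an exocyclic CH2 in o-quinone methide 13. Because C4 carries a free, acidic OH, 13 is one vinylogous keto–enol proton shift (OH to CH2) away from p-quinone 14, so the methyl group and the quinone oxidation level should arise without any oxidant. No stereocentre is formed and the racemic carbinol carbon of 11 becomes sp2. The step needs torquoselectivity and periselectivity: the donor hydroxyl rotates outward in the ring opening, which puts the allene cis to the ketene and keeps the OH from lactonising onto it, and the position of the cumulated sp carbon at the 1,6-distance favours six- over five-membered closure.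

Step 6
Reactants: 14 2,5-dimethoxy-3-methyl-6-pentadecylcyclohexa-2,5-diene-1,4-dione
Product: 16 2,5-dihydroxy-3-methyl-6-pentadecylcyclohexa-2,5-diene-1,4-dione (target), via disodium salt 15 (not isolated)
Conditions: NaOH, H2O/EtOH, 70 °C; then aq. HCl, 0 °C
Reagents that add atoms: sodium hydroxide [Na+].[OH-]
Why: Both methoxy groups are vinylogous methyl esters, so hydroxide should replace them by conjugate addition–elimination (vinylogous ester saponification) to give the stable dianion, which is protonated on acidification.

**Compound list**

1 | dimethyl squarate (3,4-dimethoxycyclobut-3-ene-1,2-dione) | COC1=C(OC)C(=O)C1=O | starting material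
2 | methoxyallene (1-methoxypropa-1,2-diene) | COC=C=C | starting material
3 | 1-lithio-1-methoxyallene | [Li]C(OC)=C=C | intermediate
4 | lithium 2,3-dimethoxy-1-(1-methoxypropa-1,2-dien-1-yl)-4-oxocyclobut-2-en-1-olate (racemic) | COC1=C(OC)C([O-])(C(OC)=C=C)C1=O.[Li+] | intermediate
5 | 2,3-dimethoxy-4-(1-methoxypropa-1,2-dien-1-yl)-4-(triethylsilyloxy)cyclobut-2-en-1-one (racemic) | COC1=C(OC)C(O[Si](CC)(CC)CC)(C(OC)=C=C)C1=O | intermediate
6 | 1-bromopentadecane | CCCCCCCCCCCCCCCBr | starting material
7 | pentadecylmagnesium bromide | CCCCCCCCCCCCCCC[Mg]Br | intermediate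
8 | bromomagnesium 2,3-dimethoxy-4-(1-methoxypropa-1,2-dien-1-yl)-1-pentadecyl-4-(triethylsilyloxy)cyclobut-2-en-1-olate (racemic, diastereomer mixture) | CCCCCCCCCCCCCCCC1([O-])C(OC)=C(OC)C1(O[Si](CC)(CC)CC)C(OC)=C=C.[Mg+2].[Br-] | intermediate
9 | 2,3-dimethoxy-4-(1-methoxypropa-1,2-dien-1-yl)-1-pentadecyl-4-(triethylsilyloxy)cyclobut-2-en-1-yl trifluoroacetate (racemic, diastereomer mixture) | CCCCCCCCCCCCCCCC1(OC(=O)C(F)(F)F)C(OC)=C(OC)C1(O[Si](CC)(CC)CC)C(OC)=C=C | intermediate
10 | 2-methoxy-4-(1-methoxypropa-1,2-dien-1-yl)-3-pentadecyl-4-(triethylsilyloxy)cyclobut-2-en-1-one (racemic) | CCCCCCCCCCCCCCCC1=C(OC)C(=O)C1(O[Si](CC)(CC)CC)C(OC)=C=C | intermediate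
11 | 4-hydroxy-2-methoxy-4-(1-methoxypropa-1,2-dien-1-yl)-3-pentadecylcyclobut-2-en-1-one (racemic) | CCCCCCCCCCCCCCCC1=C(OC)C(=O)C1(O)C(OC)=C=C | intermediate
12 | (3E)-4-hydroxy-2,5-dimethoxy-3-pentadecylhepta-1,3,5,6-tetraen-1-one (dienylketene, allene cis to the ketene) | O=C=C(OC)/C(CCCCCCCCCCCCCCC)=C(/O)C(OC)=C=C | intermediate
13 | 4-hydroxy-2,5-dimethoxy-6-methylidene-3-pentadecylcyclohexa-2,4-dien-1-one | C=C1C(OC)=C(O)C(CCCCCCCCCCCCCCC)=C(OC)C1=O | intermediate
14 | 2,5-dimethoxy-3-methyl-6-pentadecylcyclohexa-2,5-diene-1,4-dione | COC1=C(C)C(=O)C(OC)=C(CCCCCCCCCCCCCCC)C1=O | intermediate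
15 | disodium 3-methyl-6-pentadecyl-1,4-dioxocyclohexa-2,5-diene-2,5-diolate | CCCCCCCCCCCCCCCC1=C([O-])C(=O)C(C)=C([O-])C1=O.[Na+].[Na+] | intermediate
16 | 2,5-dihydroxy-3-methyl-6-pentadecylcyclohexa-2,5-diene-1,4-dione | CCCCCCCCCCCCCCCC1=C(O)C(=O)C(C)=C(O)C1=O | target

**Step count and risks**

Total steps: 6. Longest linear sequence: 5 steps (1 → 5 → 10 → 11 → 14 → 16; the Grignard branch 6 → 7 joins at step 3).

Steps most likely to fail:

Step 3. The silyl group may shift from the C4 oxygen to the neighbouring new alkoxide, so that the wrong carbinol is acylated and ionised. The anhydride may C-acylate the allenyl enol ether, or the trifluoroacetic acid set free may hydrolyse it, and the Grignard reagent may reduce or enolise the hindered ketone. The fallback sets out from 5 and 7 and comes back at 10. It replaces addition/transposition by a copper-catalysed conjugate addition–elimination (7, CuBr·SMe2 cat., THF, −78 to −40 °C). The organocopper species should add to the methoxy-bearing β-carbon C3 of the strained vinylogous ester to give the bromomagnesium enolate bromomagnesium 2,3-dimethoxy-4-(1-methoxypropa-1,2-dien-1-yl)-3-pentadecyl-4-(triethylsilyloxy)cyclobut-1-en-1-olate F1. F1 expels methoxide (E1cB) and gives 10 directly, with no alkoxide beside the silyl ether and no acylating agent or acid in the flask.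

Step 5. The hydroxyl may rotate inward and capture the ketene (lactonisation to a butenolide), the ketene may react with the allene in another mode, or the o-quinone methide may oligomerise faster than it tautomerises. The fallback sets out from 6 and comes back at 14. It builds the substitution pattern on a preformed arene instead of closing the ring. Commercial 1,2,4,5-tetramethoxybenzene is lithiated between two methoxy groups (n-BuLi, TMEDA, THF, 0 °C) to 2,3,5,6-tetramethoxyphenyllithium F2 and alkylated with 6 to give 1,2,4,5-tetramethoxy-3-pentadecylbenzene F3. A second lithiation at the last ring C–H gives 2,3,5,6-tetramethoxy-4-pentadecylphenyllithium F4, and MeI gives 1,2,4,5-tetramethoxy-3-methyl-6-pentadecylbenzene F5. Oxidative demethylation with (NH4)2Ce(NO3)6 in MeCN/H2O at 0 °C should give 14.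

Step 4. Once fluoride uncovers the oxygen, the tertiary allenyl carbinol may cyclise onto the allene or the anion may open the four-membered ring prematurely, so that 11 cannot be handled. The fallback sets out from 10 and comes back at 14. It changes the order of events and carries the silyl ether through the ring expansion. Heating 10 in toluene at 100 °C should give, by the same 4π/6π sequence and with lactonisation blocked, the silyl-protected o-quinone methide 2,5-dimethoxy-6-methylidene-3-pentadecyl-4-(triethylsilyloxy)cyclohexa-2,4-dien-1-one F6. Bu4NF/AcOH in THF at −20 °C then frees the dienol, which tautomerises to 14.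

**Further compounds**

F1 | step 3 | bromomagnesium 2,3-dimethoxy-4-(1-methoxypropa-1,2-dien-1-yl)-3-pentadecyl-4-(triethylsilyloxy)cyclobut-1-en-1-olate | CCCCCCCCCCCCCCCC1(OC)C(OC)=C([O-])C1(O[Si](CC)(CC)CC)C(OC)=C=C.[Mg+2].[Br-]
F2 | step 5 | 2,3,5,6-tetramethoxyphenyllithium | [Li]c1c(OC)c(OC)cc(OC)c1OC
F3 | step 5 | 1,2,4,5-tetramethoxy-3-pentadecylbenzene | CCCCCCCCCCCCCCCc1c(OC)c(OC)cc(OC)c1OC
F4 | step 5 | 2,3,5,6-tetramethoxy-4-pentadecylphenyllithium | [Li]c1c(OC)c(OC)c(CCCCCCCCCCCCCCC)c(OC)c1OC
F5 | step 5 | 1,2,4,5-tetramethoxy-3-methyl-6-pentadecylbenzene | CCCCCCCCCCCCCCCc1c(OC)c(OC)c(C)c(OC)c1OC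
F6 | step 4 | 2,5-dimethoxy-6-methylidene-3-pentadecyl-4-(triethylsilyloxy)cyclohexa-2,4-dien-1-one | C=C1C(OC)=C(O[Si](CC)(CC)CC)C(CCCCCCCCCCCCCCC)=C(OC)C1=O
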